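A ratio opened the meeting: the north run charged 2.58 times the free monomer of the west run, at the same 20 °C, yet its last reading stood 1.37 times as far along on a first-order scale.

| setting | west | south-west | north | teal | grey |
|---|---|---|---|---|---|
| free monomer | 0.12 M | 0.19 M | 0.31 M | 0.10 M | 0.30 M |
| initiator | 0.33 mM | 0.33 mM | 0.33 mM | 0.33 mM | 0.33 mM |
| temperature | 20 °C | 35 °C | 20 °C |  |  |
| remark | run made earlier | run made earlier | run made earlier | at 25 °C until 1.0 min, from then on at 45 °C | at 25 °C throughout |
| time |  |  |  | 2.0 min | 2.0 min |

- west (time / s: monomer in chains / %): 15.0: 3.7; 30.0: 5.5; 50.0: 7.6; 60.0: 9.4; 80.0: 11.9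
- south-west (time / s: monomer in chains / %): 10.0: 5.8; 20.0: 13.3; 30.0: 21.1; 40.0: 27.6; 50.0: 34.4
- north (time / s: monomer in chains / %): 10.0: 2.5; 20.0: 3.0; 40.0: 9.9; 60.0: 11.0; 80.0: 15.9

(each reading ± 1 percentage point)

- a reading or a percentage of monomer in chains counts all its forms, free or not

- the flask that ends with the higher amount of monomer in chains, in percent of the free monomer charged, or "neither" when 2 percentage points or less lies between them (teal / grey / neither)
- final monomer in chains, as a percentage of the free monomer charged, in teal
- final monomer in chains, as a percentage of the free monomer charged, in grey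

The first speaker defined k, an apparent first-order (pseudo-first-order) constant: minus the natural log of the fraction not in chains, divided by time. The last readings gave 0.0950 min⁻¹ for the west run and 0.130 min⁻¹ for the north run. She kept their mean, 0.112 min⁻¹, as one k for 20 °C.

The second speaker read 0.506 min⁻¹ from the south-west run at 35 °C, a ratio of 4.50. The south-west charge of 0.19 M lies between the west and north charges. The second speaker therefore took the ratio as an effect of temperature, a reading of 75.3 kJ mol⁻¹ for an apparent activation energy. So the reckoning puts k at 0.189 min⁻¹ at 25 °C and 1.27 min⁻¹ at 45 °C, the second beyond any run.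

The minute-taker proposed solving each stage of teal and joining them at the change of temperature. Exposure X is the sum of k times time over the stages, and in this reckoning the fraction in chains is one minus exp(−X). For teal, X is 1.46, of which the hot minute gives 87.1%. My reckoning is therefore 76.8% for teal and 31.4% for grey. Teal leads by 45 percentage points, more than the margin of 2 points.

The forecast named teal, with 71% for teal and 34% for grey. It argued for “mild autoacceleration, with rate increasing as chain concentration grows”. Its teal figure is lower than mine, and its grey figure is higher.

The flasks give teal as the higher, with 71.5% in teal and 37.1% in grey.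

    free monomer + initiating radical → growing radical + monomer in chains (k = 5.30 × 10⁶ M⁻¹ s⁻¹, Ea = 20.0 kJ mol⁻¹)
    initiator → 2 initiating radical (k = 6.70 × 10⁻⁴ s⁻¹, Ea = 98.0 kJ mol⁻¹)
    monomer in chains ⇌ isomer of the product (K = 1.10, k = 0.0510 s⁻¹, Ea = 83.0 kJ mol⁻¹, ΔH = −15.0 kJ mol⁻¹)
    2 growing radical → dead chain (k = 1.20 × 10⁸ M⁻¹ s⁻¹, Ea = 10.0 kJ mol⁻¹)
    free monomer + growing radical → monomer in chains + growing radical, rate k5*[growing radical]*[free monomer] (k = 1.10 × 10⁵ M⁻¹ s⁻¹, Ea = 25.0 kJ mol⁻¹)
    crystals ⇌ monomer in chains, rate k6*(cs6 - [monomer in chains]) while solid is left; crystals form when [monomer in chains] > cs6 (solubility = 12.0 mM, k = 0.270 s⁻¹)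
    (constants at 25 °C)

Read back, teal's result is an exposure of 1.26, against the 1.46 reckoned. The gap between the flasks is 34 points, more than the margin. Now take a neighbour, teal stopped at 30 s, still in its first stage at 25 °C. Its exposure is 0.189 min⁻¹ times 30 s, or 0.0945, so the reckoning gives 9.02%. That neighbour shows 8.41% of monomer in chains.

The data are calculated on assumed constants; scatter was added.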